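Substrate and reagent go one for one, so c(substrate) − c(reagent) stays at its charged 0.0800 M in each run here, and one reading of substrate gives both amounts.

| setting | alpha | gamma | eta |
|---|---|---|---|
| substrate | 0.400 M | 0.400 M | 0.400 M |
| reagent | 0.320 M | 0.320 M | 0.320 M |
| catalyst | 0.0400 M | 0.120 M | 0.0400 M |
| time |  |  | 36 h |

- alpha run (time / h: [substrate] / M): 0.72: 0.388; 1.4: 0.374; 2.6: 0.359; 5.0: 0.331; 9.5: 0.284; 18: 0.241
- gamma run (time / h: [substrate] / M): 0.72: 0.378; 1.4: 0.365; 2.6: 0.328; 5.0: 0.289; 9.5: 0.229; 18: 0.187

(each reading ± 0.004 M)

- Overall: substrate + reagent -> target, with catalyst as catalyst.
- Constant volume, constant temperature.
- "The second partner" is reagent.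
- An order is taken over about fifteen percent of the charge, up and down.

* the power of [catalyst] that the first rate follows, about the charge of the alpha run; measure it at two percent of substrate made into target
* substrate in the eta run at 36 h, as a share of the substrate charged
* which of these the readings show (a little impurity takes part of the catalyst at once / nothing beyond the main steps / the second partner is lost by itself / the catalyst dies in pairs / the catalyst rests as a dimer / the product kills the catalyst)

If the rate is first order in each partner, ln(c(substrate)/c(reagent)) climbs on a straight line. But the slope of that line holds the working catalyst, so it is the number to read. From the charge to the reading at 18 h, the readings of the alpha run rise on average by 0.0100 h⁻¹. I call this rise per hour the turning slope.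

The gamma run gives 0.0186 h⁻¹, so its slope is 1.86 times that of alpha, less than the 3.00 times as much catalyst. Across that tripling, the power of catalyst reads 0.565. That is my average over the span, not the local order asked for.

The eta run has the charge of alpha, so I carry the slope to 36 h and get 45.2% of the substrate left.

The forecast gives 0.6, 45% and "the catalyst rests as a dimer": “A sub-first order present from the start points to a dimer resting state with an active monomer.”

The flask gives 0.60, 44.2% and "the catalyst rests as a dimer".

    catalyst + substrate + reagent → target + catalyst (9.972 L² mol⁻² h⁻¹)
    2 catalyst ⇌ resting dimer, settled at all times (77.20 L mol⁻¹)

In the eta run, the balance leaves 0.0132 M of catalyst free, 32.9% of the charge; the resting dimer, the resting state here, holds the remainder. With the whole charge of the eta run free, the turning slope read from the alpha run scales to 0.0304 h⁻¹, which leaves 27.3% of the substrate at 36 h. In an eta run without the association, the forecast would be wrong by 18 percentage points. That run keeps 26.8% of the substrate at 36 h, against 44.2% with the association.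

The numbers in the tables come from a simulation with constants of no real substance.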